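## The problem

1. The target is a retrochalcone without any stereocentre. Its only stereochemical element is the E double bond Cα=Cβ, which a syn-insertion/syn-elimination olefin synthesis sets reliably.
2. Ring A (4-hydroxybenzoyl) and the three-carbon link are simple. The difficulty is ring B, a pentasubstituted benzene numbered here C1 (enone), C2 (OMe), C3 (OH), C4 (OH), C5 (1,1-dimethylallyl) and C6 (H).
3. A synthesis must join a quaternary carbon to C5 beside an oxygen-bearing carbon. It must also tell three contiguous oxygens apart so that only O–C2 is methylated, and it must put carbon on C1 and C5 but not on C6. No cheap benzene has this connectivity.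
4. In pyrogallol-type building blocks O–C2 is the hardest oxygen to address, because it is flanked on both sides and hydrogen-bonded to a C1 carbonyl group.
5. Three groups are sensitive: the 1,1-dimethylallyl group beside the free C4 hydroxyl (closure to a dihydrobenzofuran in strong acid), the C3/C4 catechol (oxidation in basic, aerated media) and the enone (conjugate addition). A C1 aldehyde para to a free C4 hydroxyl is also deactivated as its phenoxide in a basic aldol condensation.
6. The feature that opens another way is the run C1–C2–C3–C4. These are four contiguous ring atoms of which C2, C3 and C4 bear oxygen and C1 stands para to O–C4. They are followed by a two-carbon unit C5–C6 whose only substituent sits on the atom next to C4.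
7. This is the imprint of the four-membered ring of squarate 6, in which all four carbons are oxygenated, after ring expansion by a 1,1-disubstituted vinyl group. It holds provided that the fourth oxygen, on C1, is used as the handle for the enone.

## Retrosynthesis

**Disconnection 1, 20 to 18 (an O–CH3 bond is added on C3).**
- Ring B is to come from a symmetrical four-carbon block, so O–C2 and O–C3 arrive with the same alkyl group and the last step must free O–C3 only.
- The neighbouring option is an unsymmetrical squarate with a removable group on one oxygen. That would move the problem to a carbonyl addition with no strong regiochemical bias.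
- In 18 the two methoxy groups differ. The one on C3 lies beside the free C4 hydroxyl, which can carry a Lewis acid to it in a five-membered chelate (19), and it is meta to the enone. The one on C2 is conjugated with the enone and has no hydroxyl neighbour.
- The forward step must be a chelation-directed mono-demethylation that spares the alkenes.

**Disconnection 2, 18 to 13 and 16 (bond C1–Cβ).**
- The neighbouring cut, Cα=Cβ by aldol condensation, needs a formyl carbon on C1. The ring synthesis cannot deliver that carbon, and para to O–C4 it would be a poor electrophile in base.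
- Cutting C1–Cβ turns the surplus oxygen on C1 into an asset: as triflate 13 it is a Heck partner for vinyl ketone 16.
- The precursors are an arene with no side chain and a nine-carbon enone.
- The forward reaction must arylate the enone terminus and leave the neopentyl-type vinyl group untouched.

**Disconnection 3, 13 through 12 to 9 (bond C1–C6 cut, bond C1–C4 re-made).**
- Phenol 12 is the enol of dienone 11, which is the 6π product of dienylketene 10, which is the 4π opening product of cyclobutenone 9.
- This removes the aromatic ring altogether. Compound 9 is an isomer of 12 in which C1–C4 still form the squarate ring and C5–C6 are a vinyl arm on C4.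
- The cut also differentiates the two para oxygens by origin. O–C4 is the silylated carbinol oxygen and O–C1 is the ketene oxygen, born as the only free hydroxyl.
- Other cuts of ring B (bonds C2–C3, C3–C4) have no pericyclic counterpart that keeps three oxygens in place.

**Disconnection 4, 9 to 6 and 7 (bond C4–C5).**
- One carbonyl addition joins all ring atoms.
- Squarate 6 has two equivalent carbonyl groups, so there is no regiochemical question.
- Alkoxide 8 is silylated in the flask.
- The forward reaction asks only for 1,2-addition of a hindered alkenyllithium at low temperature.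

**Disconnection 5, 7 through 5 and 3 to 1.**
- The quaternary carbon is not made but bought in acid 1.
- Ketone 3 has α-hydrogens only on its methyl group. A Shapiro reaction of hydrazone 5 can therefore place lithium only on the carbon that becomes C5.

**Disconnection 6, 16 to 14 (the terminal methylene carbon).**
- A one-carbon α-methylenation of commercial ketone 14 through Mannich base 15 gives the Heck partner in one step.

## Roads not taken

**Alternative 1:** the most obvious plan.
- Cut: bond C5–C(CH3)2 by a [3,3] shift and bond Cα=Cβ by aldol condensation.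
- Forward:
  - 2,3,4-trihydroxybenzaldehyde A1 is methylated on O–C2 and prenylated on O–C4 to give 3-hydroxy-2-methoxy-4-(3-methylbut-2-enyloxy)benzaldehyde A2.
  - Aromatic Claisen rearrangement gives 3,4-dihydroxy-2-methoxy-5-(2-methylbut-3-en-2-yl)benzaldehyde A3.
  - A3 is condensed with 14.
- Why the chosen plan is better:
  - The three hydroxyls of A1 must be addressed against their natural order of reactivity. The chelated, least nucleophilic one needs the methyl group, so several masking steps precede the key step.
  - The rearrangement sets one bond only. It needs high temperature beside a free phenol that can add to the new alkene.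
  - A3 is a 4-hydroxybenzaldehyde that needs masking again for the aldol step.
  - The chosen plan differentiates the oxygens by their origin and needs one silyl group.

**Alternative 2:**
- Cut: the same bond C5–C(CH3)2, by cross-coupling.
- Forward: 5-bromo-2-methoxy-3,4-bis(methoxymethoxy)benzaldehyde A4 and 4,4,5,5-tetramethyl-2-(3-methylbut-2-enyl)-1,3,2-dioxaborolane A5 are coupled at the γ-carbon under Pd(OAc)2 and a bulky biaryl phosphine. The product is 2-methoxy-3,4-bis(methoxymethoxy)-5-(2-methylbut-3-en-2-yl)benzaldehyde A6, followed by aldol condensation and deprotection.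
- Why the chosen plan is better:
  - A4 needs the same oxygen differentiation as Alternative 1 plus a regioselective bromination.
  - The reductive elimination must form a quaternary carbon beside an ortho alkoxy group. This is the case in which γ-selectivity is least secure.
  - It changes the reagent for the same bond and does not simplify the ring.

**Alternative 3:**
- Cut: ring B by a Danheiser benzannulation.
- Forward: Wolff rearrangement of methyl (E)-2-diazo-6,6-dimethyl-3-oxoocta-4,7-dienoate A7 gives a vinylketene. It combines with methoxyethyne A8 to give methyl 4-hydroxy-2-methoxy-5-(2-methylbut-3-en-2-yl)benzoate A9.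
- Why the chosen plan is better:
  - The alkyne supplies C2 and C3, so an oxygen on C3 would need an alkyne oxygenated at both ends, which is not a practical reagent.
  - With A8, C3 arrives as C–H. It would have to be hydroxylated late, between two substituents on an ester-deactivated ring.
  - The ester needs redox adjustment and A7 needs a long run-up.
  - The squarate brings O–C2, O–C3 and O–C4 at once.

Key step: step 4

Assumption: 1, 4, 6 and 14 are taken as commercial. Compound 9 is made and used as the racemate, which has no consequence because its only stereocentre becomes the aromatic carbon C4 in step 4. Ring B numbering is used for all intermediates, and C1–C4 of cyclobutenone 9 are C1–C4 of ring B.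

## Steps

Step 1
Reactants: 1 2,2-dimethylbut-3-enoic acid
Product: 3 3,3-dimethylpent-4-en-2-one, via dilithium gem-diolate 2 (not isolated)
Conditions: MeLi (2.2 equiv), Et2O, 0 °C to rt; inverse quench into cold 1 M HCl
Reagents that add atoms: methyllithium, [Li]C
Why: Addition of MeLi to the lithium carboxylate stops at gem-diolate 2, which gives the methyl ketone only on quench; the quaternary α-carbon excludes enolization and migration of the double bond into conjugation.

Step 2
Reactants: 3 3,3-dimethylpent-4-en-2-one; 4 2,4,6-triisopropylbenzenesulfonohydrazide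
Product: 5 (E)-N'-(3,3-dimethylpent-4-en-2-ylidene)-2,4,6-triisopropylbenzenesulfonohydrazide
Conditions: cat. HCl, MeCN, rt
Reagents that add atoms: none
Why: Acid-catalysed hydrazone formation; the tert-alkyl group places the sulfonamide nitrogen syn to the methyl group (E), which is also the geometry needed for syn deprotonation in step 3.

Step 3
Reactants: 5 (E)-N'-(3,3-dimethylpent-4-en-2-ylidene)-2,4,6-triisopropylbenzenesulfonohydrazide; 6 dimethyl squarate (3,4-dimethoxycyclobut-3-ene-1,2-dione)
Product: 9 (±)-4-(3,3-dimethylpenta-1,4-dien-2-yl)-2,3-dimethoxy-4-(trimethylsilyloxy)cyclobut-2-en-1-one, via vinyllithium 7 (not isolated), via lithium alkoxide 8 (not isolated)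
Conditions: n-BuLi (2.1 equiv), THF, −78 to 0 °C; then 6, THF, −78 °C; then TMSCl (excess), −78 to 0 °C
Reagents that add atoms: chlorotrimethylsilane, C[Si](C)(C)Cl
Why: Shapiro reaction: N–H and the only available α-C–H (methyl) are removed, and loss of sulfinate and N2 leaves lithium on the future C5. Alkenyllithium reagents add 1,2 to dialkyl squarates at low temperature, and the two carbonyl groups of 6 are equivalent, so only one adduct can form. The new stereocentre is racemic and is erased in step 4.

Step 4
Reactants: 9 (±)-4-(3,3-dimethylpenta-1,4-dien-2-yl)-2,3-dimethoxy-4-(trimethylsilyloxy)cyclobut-2-en-1-one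
Product: 12 2,3-dimethoxy-5-(2-methylbut-3-en-2-yl)-4-(trimethylsilyloxy)phenol, via dienylketene 10 (not isolated), via cyclohexadienone 11 (not isolated)
Conditions: degassed p-xylene (0.02 M), 138 °C, Ar
Reagents that add atoms: none
Why: Heating cleaves the C1–C4 bond of the four-membered ring by conrotatory 4π electrocyclic opening; the silyloxy donor on C4 rotates outward, as oxygen donors do in cyclobutenone openings, so the dienyl arm turns inward and (Z)-dienylketene 10 has its CH2 terminus C6 within reach of the ketene carbon C1. Disrotatory 6π electrocyclization forms the bond C1–C6 and so closes ring B (six-membered, all-carbon) as cyclohexa-2,4-dienone 11, whose C6 methylene group enolizes irreversibly to phenol 12. The closest known reaction type is the thermal ring expansion of squarate-derived 4-alkenyl-4-oxycyclobutenones to hydroquinone derivatives (Moore rearrangement), which is established for 1-substituted vinyl arms. No stereocentre is formed, and the one in 9 becomes the aromatic carbon C4. The substitution pattern is fixed by connectivity and not by selectivity: C2 and C3 keep their methoxy groups, C4 keeps the silylated carbinol oxygen, the ketene oxygen becomes the only free hydroxyl on C1, and the vinyl arm delivers the 1,1-dimethylallyl group to C5 and hydrogen to C6. The selectivities needed are the torquoselectivity, secured by the oxygen donor on C4, and a preference of the ketene for 6π closure over [2+2] addition to the remote vinyl group, secured by the unhindered CH2 terminus and by the quaternary carbon that holds the vinyl group on the far side of the arm. Since the ring opening is reversible, any ketene of the wrong geometry returns to 9 and is drained through 10.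

Step 5
Reactants: 12 2,3-dimethoxy-5-(2-methylbut-3-en-2-yl)-4-(trimethylsilyloxy)phenol
Product: 13 2,3-dimethoxy-5-(2-methylbut-3-en-2-yl)-4-(trimethylsilyloxy)phenyl trifluoromethanesulfonate
Conditions: Tf2O, pyridine, CH2Cl2, −20 to 0 °C
Reagents that add atoms: trifluoromethanesulfonic anhydride, O=S(=O)(OS(=O)(=O)C(F)(F)F)C(F)(F)F
Why: O-Sulfonylation of the only free hydroxyl, which has just OMe and H as neighbours; O–C4 has been silylated since step 3, so no reagent has to tell the two para oxygens apart.

Step 6
Reactants: 14 1-(4-hydroxyphenyl)ethan-1-one (4'-hydroxyacetophenone)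
Product: 16 1-(4-hydroxyphenyl)prop-2-en-1-one, via Mannich base 15 (not isolated)
Conditions: (CH2O)n, i-Pr2NH·CF3CO2H (1 equiv), cat. CF3CO2H, THF, reflux; used at once, stabilized by BHT
Reagents that add atoms: formaldehyde (as paraformaldehyde), C=O
Why: α-Methylenation of an aryl methyl ketone: a Mannich reaction gives 15, which loses the hindered amine by β-elimination under the reaction conditions. The acidic medium keeps the phenol un-ionized, so aminomethylation of ring A is not expected.

Step 7
Reactants: 13 2,3-dimethoxy-5-(2-methylbut-3-en-2-yl)-4-(trimethylsilyloxy)phenyl trifluoromethanesulfonate; 16 1-(4-hydroxyphenyl)prop-2-en-1-one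
Product: 18 (E)-3-[4-hydroxy-2,3-dimethoxy-5-(2-methylbut-3-en-2-yl)phenyl]-1-(4-hydroxyphenyl)prop-2-en-1-one, via silyl ether 17 (not isolated)
Conditions: Pd(OAc)2 (5 mol %), dppp (6 mol %), Et3N, BHT, DMF, 90 °C, slow addition of 16 (1.5 equiv); then MeOH, cat. citric acid, rt
Reagents that add atoms: none
Why: Mizoroki–Heck reaction of an aryl triflate with an aryl vinyl ketone: zerovalent palladium inserts into C1–OTf, the aryl group adds to the unsubstituted terminus of the electron-poor alkene, and syn β-hydride elimination sets the E enone. The 1,1-dimethylallyl vinyl group is neopentyl-like and slower to insert, and it has no allylic hydrogen, so palladium hydride cannot isomerize it. Methanolysis then removes the silyl group wherever it has survived.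

Step 8
Reactants: 18 (E)-3-[4-hydroxy-2,3-dimethoxy-5-(2-methylbut-3-en-2-yl)phenyl]-1-(4-hydroxyphenyl)prop-2-en-1-one
Product: 20 (E)-3-[3,4-dihydroxy-2-methoxy-5-(2-methylbut-3-en-2-yl)phenyl]-1-(4-hydroxyphenyl)prop-2-en-1-one (target), via cyclic chloroborate 19 (not isolated)
Conditions: BCl3 (3.5 equiv), CH2Cl2, −78 to −10 °C; then H2O–THF, 0 °C
Reagents that add atoms: none
Why: Chelation-directed ether cleavage: the C4 hydroxyl is borylated at once and holds boron against the adjacent C3 methoxy oxygen, whose methyl group is lost to chloride with closure of the five-membered borate 19. The C2 methoxy group has no hydroxyl neighbour and its lone pair is drawn into the Lewis-acid-complexed enone, so it should be less basic and stay. Hydrolysis frees the catechol, and the monosubstituted alkene is not protonated at these temperatures.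

## Compound list

1 | 2,2-dimethylbut-3-enoic acid | C=CC(C)(C)C(=O)O | starting material
2 | dilithium 3,3-dimethylpent-4-ene-2,2-diolate | C=CC(C)(C)C(C)(O[Li])O[Li] | intermediate (not isolated)
3 | 3,3-dimethylpent-4-en-2-one | CC(=O)C(C)(C)C=C | intermediate
4 | 2,4,6-triisopropylbenzenesulfonohydrazide | CC(C)c1cc(C(C)C)c(S(=O)(=O)NN)c(C(C)C)c1 | starting material
5 | (E)-N'-(3,3-dimethylpent-4-en-2-ylidene)-2,4,6-triisopropylbenzenesulfonohydrazide | C/C(=N\NS(=O)(=O)c1c(C(C)C)cc(C(C)C)cc1C(C)C)C(C)(C)C=C | intermediate
6 | dimethyl squarate (3,4-dimethoxycyclobut-3-ene-1,2-dione) | COC1=C(OC)C(=O)C1=O | starting material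
7 | (3,3-dimethylpenta-1,4-dien-2-yl)lithium | [Li]C(=C)C(C)(C)C=C | intermediate (not isolated)
8 | lithium (±)-1-(3,3-dimethylpenta-1,4-dien-2-yl)-2,3-dimethoxy-4-oxocyclobut-2-en-1-olate | COC1=C(OC)C(O[Li])(C(=C)C(C)(C)C=C)C1=O | intermediate (not isolated)
9 | (±)-4-(3,3-dimethylpenta-1,4-dien-2-yl)-2,3-dimethoxy-4-(trimethylsilyloxy)cyclobut-2-en-1-one | COC1=C(OC)C(O[Si](C)(C)C)(C(=C)C(C)(C)C=C)C1=O | intermediate
10 | (3Z)-2,3-dimethoxy-6,6-dimethyl-5-methylidene-4-(trimethylsilyloxy)octa-1,3,7-trien-1-one | O=C=C(OC)/C(OC)=C(O[Si](C)(C)C)\C(=C)C(C)(C)C=C | intermediate (not isolated)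
11 | 2,3-dimethoxy-5-(2-methylbut-3-en-2-yl)-4-(trimethylsilyloxy)cyclohexa-2,4-dien-1-one | O=C1CC(C(C)(C)C=C)=C(O[Si](C)(C)C)C(OC)=C1OC | intermediate (not isolated)
12 | 2,3-dimethoxy-5-(2-methylbut-3-en-2-yl)-4-(trimethylsilyloxy)phenol | COc1c(O)cc(C(C)(C)C=C)c(O[Si](C)(C)C)c1OC | intermediate
13 | 2,3-dimethoxy-5-(2-methylbut-3-en-2-yl)-4-(trimethylsilyloxy)phenyl trifluoromethanesulfonate | COc1c(OS(=O)(=O)C(F)(F)F)cc(C(C)(C)C=C)c(O[Si](C)(C)C)c1OC | intermediate
14 | 1-(4-hydroxyphenyl)ethan-1-one | CC(=O)c1ccc(O)cc1 | starting material
15 | 3-(diisopropylamino)-1-(4-hydroxyphenyl)propan-1-one | CC(C)N(CCC(=O)c1ccc(O)cc1)C(C)C | intermediate (not isolated)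
16 | 1-(4-hydroxyphenyl)prop-2-en-1-one | C=CC(=O)c1ccc(O)cc1 | intermediate
17 | (E)-3-[2,3-dimethoxy-5-(2-methylbut-3-en-2-yl)-4-(trimethylsilyloxy)phenyl]-1-(4-hydroxyphenyl)prop-2-en-1-one | C=CC(C)(C)c1cc(/C=C/C(=O)c2ccc(O)cc2)c(OC)c(OC)c1O[Si](C)(C)C | intermediate (not isolated)
18 | (E)-3-[4-hydroxy-2,3-dimethoxy-5-(2-methylbut-3-en-2-yl)phenyl]-1-(4-hydroxyphenyl)prop-2-en-1-one | C=CC(C)(C)c1cc(/C=C/C(=O)c2ccc(O)cc2)c(OC)c(OC)c1O | intermediate
19 | cyclic chloroborate of 20 (2-chloro-1,3,2-benzodioxaborole spanning O–C3 and O–C4; ring A phenol drawn free) | C=CC(C)(C)c1cc(/C=C/C(=O)c3ccc(O)cc3)c(OC)c2OB(Cl)Oc12 | intermediate (not isolated)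
20 | (E)-3-[3,4-dihydroxy-2-methoxy-5-(2-methylbut-3-en-2-yl)phenyl]-1-(4-hydroxyphenyl)prop-2-en-1-one | C=CC(C)(C)c1cc(/C=C/C(=O)c2ccc(O)cc2)c(OC)c(O)c1O | target

## Step count and least certain steps

Total steps: 8. Longest linear sequence: 7 (steps 1, 2, 3, 4, 5, 7, 8). Step 6 is a one-step branch.

**Step 4 (key step).**
- Risk: the most likely failure is a slow 6π closure. In 10 the arm must take the s-cis conformation in which the tert-alkyl group on C5 is pressed against the silyloxy group on C4. If this costs too much, the ketene lives long enough to be lost by oligomerization or by reaction with traces of water. Loss of the silyl group followed by air oxidation of the electron-rich product is the second concern.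
- Fallback, from 3 and 6, back at 18. The tert-alkyl group is moved to the far end of a linear alkyne arm. The ring is then closed at C4–C5 through a diradical instead of at C1–C6 by electrocyclization, and the para oxygens are told apart by hindrance instead of by origin.
  - Ketone 3 is taken in one flask (LDA; ClP(O)(OEt)2; LDA) through diethyl 3,3-dimethylpenta-1,4-dien-2-yl phosphate F1 to 3,3-dimethylpent-4-en-1-yne F2.
  - The lithium acetylide of F2 adds to 6 to give (±)-4-(3,3-dimethylpent-4-en-1-yn-1-yl)-4-hydroxy-2,3-dimethoxycyclobut-2-en-1-one F3.
  - Thermolysis takes the enynylketene course to 2,3-dimethoxy-5-(2-methylbut-3-en-2-yl)cyclohexa-2,5-diene-1,4-dione F4.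
  - Na2S2O4 gives 2,3-dimethoxy-5-(2-methylbut-3-en-2-yl)benzene-1,4-diol F5.
  - The C1 hydroxyl, far from the tert-alkyl group, is triflated in preference to give 4-hydroxy-2,3-dimethoxy-5-(2-methylbut-3-en-2-yl)phenyl trifluoromethanesulfonate F6.
  - A Heck reaction of F6 with 16 gives 18.

**Step 3.**
- Risk: the hindered dianion may fragment incompletely, or 7 may be protonated by THF during the warm-up. The lithium sulfinate that accompanies 7 consumes silyl chloride. A slow first addition leaves time for a second addition to 8.
- Fallback, from 3, back at 7: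
  - Hydrazine hydrate gives (E)-(3,3-dimethylpent-4-en-2-ylidene)hydrazine F7.
  - Iodine and 1,1,3,3-tetramethylguanidine (Barton vinyl iodide synthesis) give 2-iodo-3,3-dimethylpenta-1,4-diene F8, which can be purified.
  - Exchange with t-BuLi at −78 °C gives 7 free of sulfinate.

**Step 7.**
- Risk: oxidative addition into an electron-rich, ortho-substituted triflate is slow. Meanwhile 16 can polymerize or oligomerize by oxa-Michael addition of its own phenol under amine base. Hydrolysis of the triflate is a lesser concern.
- Fallback, from 13, back at 18:
  - The unstable enone is avoided. Reductive carbonylation (Pd(OAc)2, dppp, CO, Et3SiH, Et3N, DMF) gives 2,3-dimethoxy-5-(2-methylbut-3-en-2-yl)-4-(trimethylsilyloxy)benzaldehyde F9.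
  - Claisen–Schmidt condensation of F9 with 14 in concentrated KOH–EtOH, which also removes the silyl group, gives 18.

**Step 8.**
- Risk: free BCl3 may go on to cleave the hindered C2 methoxy group if the mixture is warmed too far. The acid set free at the quench may also drive addition of the C4 hydroxyl to the neighbouring alkene.
- Fallback, from 18, back at 20:
  - An oxidative, non-acidic demethylation is used. 2-Iodoxybenzoic acid (IBX) delivers oxygen only to the ortho carbon of the electron-rich C4 phenol that can leave as a quinone, which is C3. Methanol is lost, giving 4-[(E)-3-(4-hydroxyphenyl)-3-oxoprop-1-enyl]-3-methoxy-6-(2-methylbut-3-en-2-yl)cyclohexa-3,5-diene-1,2-dione F10. The acyl-deactivated ring A phenol should not react.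
  - Aqueous Na2S2O4 in the same flask reduces F10 to 20.

## Further compounds

F1 | step 4 | diethyl 3,3-dimethylpenta-1,4-dien-2-yl phosphate | C=C(OP(=O)(OCC)OCC)C(C)(C)C=C
F2 | step 4 | 3,3-dimethylpent-4-en-1-yne | C#CC(C)(C)C=C
F3 | step 4 | (±)-4-(3,3-dimethylpent-4-en-1-yn-1-yl)-4-hydroxy-2,3-dimethoxycyclobut-2-en-1-one | COC1=C(OC)C(O)(C#CC(C)(C)C=C)C1=O
F4 | step 4 | 2,3-dimethoxy-5-(2-methylbut-3-en-2-yl)cyclohexa-2,5-diene-1,4-dione | COC1=C(OC)C(=O)C(C(C)(C)C=C)=CC1=O
F5 | step 4 | 2,3-dimethoxy-5-(2-methylbut-3-en-2-yl)benzene-1,4-diol | COc1c(O)cc(C(C)(C)C=C)c(O)c1OC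
F6 | step 4 | 4-hydroxy-2,3-dimethoxy-5-(2-methylbut-3-en-2-yl)phenyl trifluoromethanesulfonate | COc1c(OS(=O)(=O)C(F)(F)F)cc(C(C)(C)C=C)c(O)c1OC
F7 | step 3 | (E)-(3,3-dimethylpent-4-en-2-ylidene)hydrazine | C/C(=N\N)C(C)(C)C=C
F8 | step 3 | 2-iodo-3,3-dimethylpenta-1,4-diene | C=C(I)C(C)(C)C=C
F9 | step 7 | 2,3-dimethoxy-5-(2-methylbut-3-en-2-yl)-4-(trimethylsilyloxy)benzaldehyde | COc1c(C=O)cc(C(C)(C)C=C)c(O[Si](C)(C)C)c1OC
F10 | step 8 | 4-[(E)-3-(4-hydroxyphenyl)-3-oxoprop-1-enyl]-3-methoxy-6-(2-methylbut-3-en-2-yl)cyclohexa-3,5-diene-1,2-dione | C=CC(C)(C)C1=CC(/C=C/C(=O)c2ccc(O)cc2)=C(OC)C(=O)C1=O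
A1 | alternative 1 | 2,3,4-trihydroxybenzaldehyde | O=Cc1ccc(O)c(O)c1O
A2 | alternative 1 | 3-hydroxy-2-methoxy-4-(3-methylbut-2-enyloxy)benzaldehyde | COc1c(C=O)ccc(OCC=C(C)C)c1O
A3 | alternative 1 | 3,4-dihydroxy-2-methoxy-5-(2-methylbut-3-en-2-yl)benzaldehyde | COc1c(C=O)cc(C(C)(C)C=C)c(O)c1O
A4 | alternative 2 | 5-bromo-2-methoxy-3,4-bis(methoxymethoxy)benzaldehyde | COCOc1c(Br)cc(C=O)c(OC)c1OCOC
A5 | alternative 2 | 4,4,5,5-tetramethyl-2-(3-methylbut-2-enyl)-1,3,2-dioxaborolane | CC(C)=CCB1OC(C)(C)C(C)(C)O1
A6 | alternative 2 | 2-methoxy-3,4-bis(methoxymethoxy)-5-(2-methylbut-3-en-2-yl)benzaldehyde | COCOc1c(C(C)(C)C=C)cc(C=O)c(OC)c1OCOC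
A7 | alternative 3 | methyl (E)-2-diazo-6,6-dimethyl-3-oxoocta-4,7-dienoate | COC(=O)C(=[N+]=[N-])C(=O)/C=C/C(C)(C)C=C
A8 | alternative 3 | methoxyethyne | C#COC
A9 | alternative 3 | methyl 4-hydroxy-2-methoxy-5-(2-methylbut-3-en-2-yl)benzoate | COC(=O)c1cc(C(C)(C)C=C)c(O)cc1OC
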